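**Retrosynthetic overview**
- The target 6 comes from 5,7-dibromo-1H-indole 5 by electrophilic bromination at C3, done last because the N–H 3-bromoindole is the most sensitive compound of the route.
- Indole 5 is disconnected across C2=C3: a reductive carbonyl-to-carbonyl coupling of the formamido aldehyde 3 forms this bond and closes the pyrrole ring onto the finished dibromobenzene ring, the only ring formed in the route.
- Structural feature used: C2 and C3 are adjacent CH carbons, C3 bound to C3a and C2 bound to N1, so each maps onto a formyl carbon (ArCHO and NHCHO). The bromines at C5 and C7 are already in place in the commercial aminobenzaldehyde 1.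
- Compound 3 comes from 1 and formic acid 2 by N-formylation.

Key step: step 2

Remark: reagents that put no carbon into the target (Ac2O, TiCl3, Zn, NBS) stand on the Conditions lines and carry no number.

**Step 1**
Reactants: 1 2-amino-3,5-dibromobenzaldehyde; 2 formic acid
Product: 3 N-(2,4-dibromo-6-formylphenyl)formamide
Conditions: HCO2H/Ac2O (premixed, 55 °C, 2 h, then cooled), 1, THF, 0 °C to rt (40 °C if slow)
Reagents that add atoms: formic acid (2), O=CO, transferred as acetic formic anhydride, CC(=O)OC=O
Why: N-formylation with a mixed anhydride, in which acetic formic anhydride passes on its more electrophilic and less hindered formyl group and so should acylate even this deactivated, ortho-disubstituted aniline, leaving the aryl aldehyde and both C–Br bonds untouched.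

**Step 2**
Reactants: 3 N-(2,4-dibromo-6-formylphenyl)formamide
Product: 5 5,7-dibromo-1H-indole, via titanium 5,7-dibromoindoline-2,3-diolate 4 (not isolated)
Conditions: TiCl3 (4 equiv), Zn dust (8 equiv), DME, reflux, Ar, 2 h; then 3 in DME by syringe pump over 3 h, reflux 1 h more; filtration through silica (EtOAc)
Reagents that add atoms: none
Why: Low-valent titanium, formed from TiCl3 and zinc and formally divalent, gives one electron to the aryl aldehyde, the more easily reduced of the two carbonyl groups, and the titanium-bound ketyl carbon (the future C3) adds to the titanium-coordinated formamide carbonyl carbon (the future C2). This closes the pyrrole ring in a 5-exo-trig mode and gives the titanium diolate 4, which the oxophilic metal deoxygenates to the C2=C3 double bond, a loss that is helped by the aromaticity of the indole that results. The closest known reaction type is the titanium-mediated intramolecular oxo-amide coupling of 2-acylamino aryl carbonyl compounds to indoles, a McMurry-type reductive coupling. No stereocenter remains, since the two centres of 4 are both erased in the deoxygenation. The step needs chemoselectivity for ring closure over bimolecular pinacol or stilbene formation of the aldehyde and over reduction of the two C–Br bonds. The ortho placement lets one titanium centre hold both carbonyl oxygens so that closure outruns any bimolecular path, slow addition into dilute reagent supports this, and the zinc-derived reagent is too weak a reductant to attack aryl bromides, as McMurry couplings of bromoaryl ketones show.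

**Step 3**
Reactants: 5 5,7-dibromo-1H-indole
Product: 6 3,5,7-tribromo-1H-indole
Conditions: NBS (1.0 equiv), DMF, 0 °C, dark; aq. Na2S2O3/NaHCO3 work-up
Reagents that add atoms: N-bromosuccinimide, O=C1CCC(=O)N1Br
Why: Electrophilic aromatic substitution at C3, the enamine-like and most nucleophilic position of the indole, while the benzene ring is deactivated by its two bromines and one equivalent of NBS at 0 °C should stop before C2 reacts.

**Compound list**
1 | 2-amino-3,5-dibromobenzaldehyde | Nc1c(Br)cc(Br)cc1C=O | starting material
2 | formic acid | O=CO | starting material
3 | N-(2,4-dibromo-6-formylphenyl)formamide | O=CNc1c(Br)cc(Br)cc1C=O | intermediate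
4 | titanium 5,7-dibromoindoline-2,3-diolate (drawn as the free 2,3-diol; configuration at C2 and C3 not defined, both centres are lost in the same step) | OC1Nc2c(Br)cc(Br)cc2C1O | intermediate
5 | 5,7-dibromo-1H-indole | Brc1cc(Br)c2[nH]ccc2c1 | intermediate
6 | 3,5,7-tribromo-1H-indole | Brc1cc(Br)c2[nH]cc(Br)c2c1 | target

**Step count**
Total steps: 3. Longest linear sequence: 3.

**Steps most likely to fail**

Step 2 (highest risk). The aldehyde may couple with a second molecule (pinacol or stilbene formation) faster than it closes onto the weakly electrophilic formamide, or be reduced to the benzylic alcohol; partial loss of bromine is a lesser risk. The fallback gives up the reductive coupling and brings in C2 as a one-carbon ylide. It sets out from compound 1: Wittig reaction with the ylide from (methoxymethyl)triphenylphosphonium chloride and potassium tert-butoxide (excess, THF, 0 °C to rt) should give the enol ether 2,4-dibromo-6-(2-methoxyethenyl)aniline F1 as an E/Z mixture. Acid (TFA in CH2Cl2 or aqueous HCl in THF) should unmask the arylacetaldehyde, which condenses with the ortho amine and loses methanol to aromatise. The route is rejoined at compound 5.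

Step 1. Acylation of the amine may stall, because the nitrogen is flanked by bromine and by the formyl group, to which it is conjugated and hydrogen-bonded; slow formyl transfer would also let N-acetylation compete. The fallback removes the conjugation before acylation and restores the aldehyde afterwards. It sets out from compound 1: NaBH4 in MeOH at 0 °C should give (2-amino-3,5-dibromophenyl)methanol F2. Excess acetic formic anhydride then formylates nitrogen and oxygen to (3,5-dibromo-2-formamidophenyl)methyl formate F3. Brief KHCO3 in MeOH at 0 °C cleaves only the formate ester to N-[2,4-dibromo-6-(hydroxymethyl)phenyl]formamide F4. MnO2 in CH2Cl2 oxidises the benzylic alcohol, and the route is rejoined at compound 3.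

Step 3. Bromination may run on to C2, and the N–H 3-bromoindole may decompose under acid, light or on silica during isolation. The fallback carries out the bromination on an N-protected, deactivated indole that can be purified and stored. It sets out from compound 5: NaH and benzenesulfonyl chloride in DMF at 0 °C should give 5,7-dibromo-1-(phenylsulfonyl)indole F5. Br2 in CH2Cl2 at rt brominates C3 only, giving 3,5,7-tribromo-1-(phenylsulfonyl)indole F6. KOH in 1,4-dioxane–H2O at 50 °C removes the sulfonyl group from the electron-poor indole nitrogen, and the route is rejoined at compound 6.

**Further compounds**
F1 | step 2 | 2,4-dibromo-6-(2-methoxyethenyl)aniline (E/Z mixture) | COC=Cc1cc(Br)cc(Br)c1N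
F2 | step 1 | (2-amino-3,5-dibromophenyl)methanol | Nc1c(Br)cc(Br)cc1CO
F3 | step 1 | (3,5-dibromo-2-formamidophenyl)methyl formate | O=CNc1c(Br)cc(Br)cc1COC=O
F4 | step 1 | N-[2,4-dibromo-6-(hydroxymethyl)phenyl]formamide | O=CNc1c(Br)cc(Br)cc1CO
F5 | step 3 | 5,7-dibromo-1-(phenylsulfonyl)indole | O=S(=O)(c1ccccc1)n1ccc2cc(Br)cc(Br)c21
F6 | step 3 | 3,5,7-tribromo-1-(phenylsulfonyl)indole | O=S(=O)(c1ccccc1)n1cc(Br)c2cc(Br)cc(Br)c21
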